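The numbers in the tables stem from a simulated flask for an exercise.

Slowness is what we reckon with first in this flask, whose catalyst is 0.203% of the starting-material charge, so each catalyst must turn over 492 times to use up that charge.

| flask | starting material | partner | scavenger | free catalyst | remark | time |
|---|---|---|---|---|---|---|
| amber | 0.059 M | 0.295 M (fed, over 30 min) | 0.059 M | 0.17 mM | run made earlier |  |
| blue | 0.059 M | 0.295 M (fed, over 30 min) | 0.059 M | 0.26 mM | run made earlier |  |
| flask | 0.059 M | 0.295 M (fed, over 30 min) | 0.0590 M | 0.12 mM |  | 15 h |

- amber (time / h: starting material / %, product / %): 0.833: 91.7, 8.0; 2.50: 71.8, 26.8; 4.00: 55.0, 44.1; 6.00: 36.2, 62.5; 10.0: 10.2, 90.1; 12.0: 4.6, 95.3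
- blue (time / h: starting material / %, product / %): 0.833: 87.8, 12.8; 2.50: 59.1, 41.4; 4.00: 35.8, 64.4; 6.00: 15.1, 85.2; 10.0: 0, 98.0; 12.0: 0, 99.1

(each reading ± 0.5 percentage points)

* part of the starting material that has reacted at 15 h
* share of the unused partner that is free and not bound as idle adduct, at 15 h

- the earlier runs do not show how much of partner is bound; that part of a forecast is a guess

1. Amber, from 0.833 h to 6.00 h, gives 37.3 h⁻¹: this is the turnover frequency, the fraction of the charge used per hour divided by the catalyst's fraction of the charge. Blue, from 0.833 h to 4.00 h, which spans nearly the same fall in starting material, gives 37.3 h⁻¹, so with the other charges held, the rate follows the catalyst.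

2. At that pace the flask makes 560 turnovers in 15 h, more than the 492 required, which promises complete use of the starting material, the limiting reagent, with partner charged at 5.00 times its amount.

3. But the pace does not hold, since amber between 10.0 h and 12.0 h manages 9.72 h⁻¹, slower than before, so the straight count fails.

4. We therefore match catalyst times hours instead: the flask's 15 h equals amber at 10.6 h, where interpolation leaves 8.55%, and we commit to 91.5% reacted.

5. One doubt remains: the flask's 15 h lies beyond amber's last reading at 12.0 h, and our match of catalyst times hours takes it that no catalyst is lost over that stretch, which we cannot compute away. How much partner is bound the runs do not show.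

The forecast gives 92% reacted, close to our figure, and 82% of the unused partner free, of which it says: “Binding strength is unknown, so this is a guess”.

The flask gives 92.4% reacted and 97.8% free, so the first figure holds and the second stands 16 percentage points low. At 15.0 h the idle adduct is 1.78% of the partner charge, with 79.7% of that charge still free. In turnovers, the flask has made 454 per catalyst, a mean of 30.3 h⁻¹, below the 37.3 h⁻¹ read early in amber.

    partner + free catalyst → catalyst intermediate A (k = 500 M⁻¹ h⁻¹)
    starting material + catalyst intermediate A → catalyst intermediate B (k = 3400 M⁻¹ h⁻¹)
    catalyst intermediate B ⇌ released group + catalyst intermediate C (K = 0.380 M, k = 3800 h⁻¹)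
    catalyst intermediate C → catalyst intermediate D (k = 94.0 h⁻¹)
    catalyst intermediate D → free catalyst + product (k = 4500 h⁻¹)
    partner + released group ⇌ idle adduct, settled at all times (K = 9.70 M⁻¹)
    scavenger + released group → scavenged by-product (k = 58.0 M⁻¹ h⁻¹)

The neighbour charged with 0.24 M of starting material needs 2000 turnovers, of which 37.3 h⁻¹ over 15 h supplies 28.0%, though that frequency was read at 0.059 M. The computed neighbour has reacted 35.3%, a mean of 47.1 h⁻¹.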